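1. In a one-step world, Z and Q give J on G at rate a·cG·cZ·cQ, and Q is spent on nothing else. At a fixed conversion cZ and cQ then stand the same whatever G was charged, so the order in G is 1.

the same everywhere: G 20 µM

|  | Z | Q | remark |
|---|---|---|---|
| delta | 20 mM | 42 mM | run made earlier |
| alpha | 20 mM | 66 mM | run made earlier |
| theta | 40 mM | 30 mM | run made earlier |
| flask | 20 mM | 30.0 mM |  |

| run | time / min | J / % | Z / % |
|---|---|---|---|
| delta | 1.33 | 22.1 | 78.4 |
| delta | 3.00 | 32.9 | 67.0 |
| delta | 6.00 | 41.5 | 58.3 |
| delta | 10.0 | 46.9 | 53.9 |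
| alpha | 0.833 | 22.4 | 78.4 |
| alpha | 2.00 | 33.5 | 66.6 |
| alpha | 4.00 | 43.2 | 56.9 |
| alpha | 10.0 | 53.6 | 46.4 |
| theta | 0.833 | 10.0 | 88.8 |
| theta | 2.00 | 17.3 | 81.5 |
| theta | 4.00 | 23.8 | 75.2 |
| theta | 10.0 | 29.7 | 68.9 |

(standard deviation of a reading: 0.5 percentage points)

- apparent order in G when 5.0% of the Z are converted (percent change of the rate of making J for one percent more G charged)

- no earlier run changes the charge of G; that part of a forecast is a guess

2. The alpha run refuses that world. Its J reads 0.0107 M at 10.0 min, so a one-step world keeps cQ near 0.0553 M at that time. Yet Z loses 22 percentage points in the first 0.833 min and 10 points from 4.00 min to 10.0 min.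

3. My reckoning supposes that Q destroys itself in pairs without G, so ln cQ falls at 2k·cQ. That makes the clock cQ-charge × time, and delta and alpha agree: Z stands at 78.4% and 78.4% at 3.35 M·s and 3.30 M·s. No run varies G, so this remains my supposition.

4. Now I divide the fall of ln cZ, a·cG·cQ, by the fall of ln cQ. Time and cQ drop out, leaving the race number n = a·cG/(2k), a selectivity factor: the fall in ln cZ per unit fall in ln cQ.

5. Late, cQ falls nearly inversely with time, so n is close to the fall of ln cZ per unit of ln t. Alpha's readings from 2.00 min to 10.0 min give n = 0.225.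

6. In the flask, with alpha's n, ln(charged cQ/cQ) at conversion 5.0% is L = 0.228. One percent more G raises n one percent, lowers L one percent of itself, and so raises cQ by L percent. My order for the flask is therefore 1.23.

The forecast gives 1.06, lower than mine: “No run varies G, so this is a guess.”

The flask gives 1.2.

    Z + G ⇌ E (K = 14.0 /M, k = 2.00 × 10⁵ /M/s)
    Q + E ⇌ D (K = 13.0 /M, k = 41000 /M/s)
    D → G + J (k = 48.0 /s)
    2 Q → X (k = 0.220 /M/s)

At 0.800 min the flask holds X at 5.35 mM, which took 0.0107 M of Q, against J at 2.56 mM. With n = 0.225, the Z left at that time, 87.2%, raised to the power 4.44, gives Q at 54.4% of its charge, and the flask holds 55.8%.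

The earlier runs and the new flask are simulated with made-up constants, and the scatter is random.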